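The numbers of this flask belong to no real substance; what happens was integrated by code.

At early times the free catalyst meets the impurity while the first solid dissolves; this is the flask, with what we ask of it:

solid substrate 0.50 mM; free catalyst 10 µM (in portions, 4); impurity 1.2 µM; time 25 min; the portions of free catalyst follow each other after 1.5 s, the first at the start

    starting material + free catalyst ⇌ target + free catalyst, rate k1*[starting material]*[free catalyst] forward; the back reaction follows from the equilibrium constant (K1 = 0.89, k1 = 63000 L mol⁻¹ s⁻¹)
    target + free catalyst ⇌ isomer of the product + free catalyst, rate k2*[free catalyst]*[target] forward; the back reaction follows from the equilibrium constant (K2 = 3.7, k2 = 71000 L mol⁻¹ s⁻¹)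
    isomer of the product ⇌ starting material (k3 = 0.17 s⁻¹)
    solid substrate ⇌ starting material, rate k4*(cs4 - [starting material]) while solid is left; crystals form when [starting material] > cs4 (cs4 = 0.021 mM, k4 = 7.7 s⁻¹)
    free catalyst + impurity → spent catalyst (k5 = 1.9 × 10⁷ L mol⁻¹ s⁻¹)

- solid, in amounts per volume of the solution: solid substrate
- at the start none of the solid substrate is in solution
- what has only dissolved of solid substrate counts as not reacted
- the reaction counts as stopped when no species that holds the solid substrate changes by six tenths of a point or more over the second half of the time
- run time (flask): 25 min

1. the state of affairs at 25 min: stopped, and by what, or still going (for what has run out or reacted, a solid counts together with what of it has only dissolved) (it is still moving / forward and back rates have come level / no working catalyst is left / all of the solid substrate has reacted)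
2. part of the solid substrate that has turned into other species by 25 min (what has only dissolved does not count)
3. amount of target at 25 min, in percent of the solid substrate charged
4. amount of isomer of the product at 25 min, in percent of the solid substrate charged

First instants. The opening portion, 2.50 µM of free catalyst, removes the impurity on a time of about

t(impurity) = 0.0211 s

This is shorter than the gap of 1.5 s between portions, so by our reckoning 1.2 µM of catalyst is lost before the second portion lands, and 1.30 µM stays free. The whole charge then leaves c(free catalyst) = 8.80 µM.

Middle. With the catalyst steady, the two catalysed steps are pseudo-first-order. The isomer of the product leaves by the back catalysed step and by the uncatalysed step together, on a time of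

t(isomer) = 2.95 s

A dip in c(starting material) refills from the solid on 0.130 s, faster than that, so while solid lasts we hold c(starting material) near its solubility, 0.021 mM.

End. Since t(isomer) is short against 25 min, we expect equilibrium over a saturated solution:

c(target) = 0.89 × 0.021 mM = 0.0187 mM

c(isomer) = 3.7 × c(target) = 0.0692 mM

Their sum is the saturation capacity, the concentration of reacted forms that a solution saturated in starting material holds at equilibrium:

capacity = 0.0878 mM

The symmetric case is the zero of the scale: with every form equally favoured, the capacity is 2 solubilities, and here it is 4.18. The capacity plus the dissolved starting material comes to 0.109 mM, less than the charge of 0.50 mM, so solid remains. We therefore reckon a conversion of 17.6%, with 3.74% target and 13.8% isomer of the product, and forward and back rates level.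

The forecast says forward and back rates have come level, with conversion 17.57%, target 3.74% and isomer of the product 13.83%, on the ground that “Undissolved solid remains and holds the starting material”.

The simulation gives forward and back rates have come level, with conversion 17.6%, target 3.74% and isomer of the product 13.8%. In this flask half of that conversion stood at 0.0702 min, short against 25 min. The capacity and the dissolved starting material together leave 78.2% of the charge as undissolved solid, and this flask holds 78.2% of solid substrate at 25.0 min.

Take the neighbour flask with 0.20 mM of solid substrate. The total of 0.109 mM is still below that charge, so the same capacity gives a conversion of 43.9% and target 9.35%. The simulation of that flask gives 43.9%, with target 9.35% and isomer of the product 34.6%.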